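**Two charges.** I begin from the ratio of the charges: 0.140 M of the reagent Jb against 0.20 M of the substrate Ja, with less Jb. If one round of the catalyst Jc takes one Jb and one Ja and returns Jc with one Jf, as the suspected steps say, then Jb is the limiting reagent. I call the ratio the ceiling, 70.0%: the conversion of Ja at which Jb is spent.

- summer: Ja 0.20 M; Jb 0.14 M; Jc 10 mM; the very flask that is asked about, followed so far
- flask: Ja 0.20 M; Jb 0.140 M; Jc 10 mM

summer run (percent of the Ja charged)

| time / h | Jf / % | Ja / % |
|---|---|---|
| 0.833 | 6 | 97 |
| 2.50 | 17 | 84 |
| 4.00 | 24 | 76 |
| 6.00 | 31 | 65 |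
| 10.0 | 46 | 52 |
| 12.0 | 52 | 48 |

(standard deviation of a reading: 2 percentage points)

- apparent order in Jc when 50% of the Ja are converted (percent change of the rate of making Jf for one percent more Jc charged)
- factor on the rate of making Jf when 50% of the Ja are converted if Jc is charged twice over

- what was read earlier has a scatter of 2 percentage points, one standard deviation
- on the list of suspects stand: Jg -> Jh; Jk -> Jc + Jf; Jc -> Jd; Jb + Jc -> Jg; Jb <-> Je; Ja + Jh -> Jj; Jj -> Jk
- no earlier run changes the charge of Jc; that part of a forecast is a guess

**First estimate.** The ceiling ties the stock of Jb, meaning the share not yet spent with Je counted, to conversion: it is one minus conversion over ceiling. At 50% this flask therefore has 40.0 mM left, and that amount doesn't depend on the charge of Jc. So the rate should follow Jc, with order one and a factor of 2.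

**First doubt.** Perhaps Jc dies, and then a larger charge arrives at 50% sooner with more of it alive, which raises the order. I test this on the summer run. The rate between 6.00 h and 12.0 h, over the rate up to 2.50 h, reads 0.515. The stock of Jb at the middle of those windows gives a ratio of 0.463. With a scatter of 2 percentage points per reading, the rate ratio reads higher than the stock ratio, so these readings ask for no dying Jc.

**Second doubt.** Jg, Jh, Jj and Jk each hold a Jb. The 10 mM of Jc is a quarter of that stock, and charged twice over it is half. The bound part is missing from what reacts, and I can't read its size. I therefore commit to an order just under one and a factor just under 2.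

**The forecast.** It differs from my reckoning. It gives an order of 1.3 (1 to 2.2) and a factor of 2.5 (2 to 3.6), on the ground: “Substrate depletion probably accounts for most of it, with modest deactivation”.

**The flask.** The order is 0.91 and the factor 1.88.

    Jg → Jh (k = 5.00 h⁻¹)
    Jk → Jc + Jf (k = 470 h⁻¹)
    Jc → Jd (k = 2.30 × 10⁻⁴ h⁻¹)
    Jb + Jc → Jg (k = 23.0 M⁻¹ h⁻¹)
    Jb ⇌ Je (K = 0.450, k = 0.190 h⁻¹)
    Ja + Jh → Jj (k = 160 M⁻¹ h⁻¹)
    Jj → Jk (k = 9.90 h⁻¹)

In this flask Jd, the one form outside the working round, holds 0.254% of the catalyst at 15.0 h. The ceiling of 70.0% marks the end of this flask: after 300 h, Jb stands at 0% and Jf at 70.0%.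

The earlier runs and the new flask were generated by integration for an exercise; the scatter is artificial.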